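**Plan**

- Locants used below: ring C1 (carries the side chain), C2 (CH2), C3 (CHOH), C4 (C(CH3)OH), C5 (CH–O‑angeloyl), C6 (CHOH); side chain C7 (=C14H2), C8 (CHOH), C9 (CH2), C10 (CH–O‑angeloyl), C11 (C(CH3)2OH).
- Retrosynthesis: C8 carbinol → ketone; C3/C4 diol → epoxide → C3=C4 alkene; the two angelate C–O bonds; then the C1–C7 bond, cut inside a temporary five‑membered ring (mixed methyl ketal of the C8 ketone with O–C6, a 2‑methoxy‑3‑methylidene‑tetrahydrofuran); then the ketal bond O6–C8 and the C8–C9 bond.
- Enabling feature: O–C6 is cis‑vicinal to the C1–C7 bond and C8 is oxygenated, so O6–C6–C1–C7–C8 can be closed through O6–C8; a vinyl radical at C7 hung from O–C6 can reach only the syn face of C1 of the ring diene C1=C2–C3=C4.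
- Forward: the carbocycle is bought; dienol 4 (two steps) and allene 14 (three steps, C8–C9 by epoxide opening) are tied through O6–C8 by iodoketalisation (step 6); 5‑exo radical cyclisation (step 7) forms C1–C7 and the temporary tetrahydrofuran; then deprotection, epoxidation, angeloylation, acid hydrolysis (opens ketal ring and epoxide) and ketone reduction.
- Stereochemistry: C5, C6 (diol 1) and C10 (glycidate 5) are bought; C1 is relayed from C6 by the cis ring fusion; C4 and C3 are relayed from C5 by hydroxyl‑directed epoxidation and trans‑diaxial opening; C8 is set by the oxazaborolidine reagent.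

Key step: step 7

Assumption: diol 1 (the cis‑dihydrodiol from microbial dioxygenation of toluene) and angelic anhydride 21 are treated as purchasable; ketals 16–23 are carried as C8 epimer mixtures because C8 becomes a ketone in step 11.

**Route**

Step 1
Reactants: 1 (1S,2R)-3-methylcyclohexa-3,5-diene-1,2-diol; 2 4-methoxybenzaldehyde dimethyl acetal
Product: 3 (3aR,7aS)-2-(4-methoxyphenyl)-4-methyl-3a,7a-dihydro-1,3-benzodioxole (both acetal epimers)
Conditions: TsOH·H2O (2 mol%), CH2Cl2, −20 °C; Et3N
Reagents that add atoms: 4-methoxybenzaldehyde dimethyl acetal, COC(OC)c1ccc(OC)cc1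
Why: Acid‑catalysed transacetalisation of the cis‑1,2‑diol should give the cis‑fused 4‑methoxybenzylidene acetal; C5 and C6 are the bought stereocentres and the acetal epimers converge in step 2.

Step 2
Reactants: 3 4-methoxybenzylidene acetal
Product: 4 (1S,6R)-6-[(4-methoxyphenyl)methoxy]-5-methylcyclohexa-2,4-dien-1-ol (free HO–C6; PMB ether on O–C5)
Conditions: i-Bu2AlH (3 equiv), CH2Cl2, −78 → −20 °C; aq. potassium sodium tartrate
Reagents that add atoms: none
Why: Regioselective reductive acetal opening: aluminium should bind the less hindered acetal oxygen (on C6, remote from the C4 methyl), that C–O bond breaks and hydride reduces the oxocarbenium ion, leaving the 4‑methoxybenzyl ether on O–C5 and the hydroxyl on C6 without touching a stereocentre.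

Step 3
Reactants: 5 methyl (2R)-oxirane-2-carboxylate; 6 methylmagnesium chloride
Product: 7 2-[(2R)-oxiran-2-yl]propan-2-ol
Conditions: MeMgCl (2.2 equiv), THF, −78 → −40 °C; aq. NH4Cl
Reagents that add atoms: methylmagnesium chloride, C[Mg]Cl
Why: Double Grignard addition to the ester at low temperature should outrun attack on the epoxide; C10 is the bought stereocentre and is not touched.

Step 4
Reactants: 7 epoxy alcohol; 8 triethylsilyl trifluoromethanesulfonate
Product: 9 triethyl{[2-((2R)-oxiran-2-yl)propan-2-yl]oxy}silane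
Conditions: Et3SiOTf, 2,6-lutidine, CH2Cl2, −78 °C
Reagents that add atoms: triethylsilyl trifluoromethanesulfonate, CC[Si](CC)(CC)OS(=O)(=O)C(F)(F)F
Why: Silyl triflate silylation of the tertiary alcohol under buffered conditions that leave the epoxide intact.

Step 5
Reactants: 10 methoxyallene; 9 silylated epoxide; 11 4-methoxybenzyl bromide
Product: 14 {[(3R)-5-methoxy-3-[(4-methoxyphenyl)methoxy]-2-methylhepta-5,6-dien-2-yl]oxy}triethylsilane (allene C14=C7=C8(OMe); C10 R), via 1-lithio-1-methoxyallene 12 (not isolated), via lithium alkoxide of the opened epoxide 13 (not isolated)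
Conditions: n-BuLi, THF, −40 °C; 9, −78 → 0 °C; 4-MeOC6H4CH2Br, Bu4NI (cat.), HMPA, 0 → 23 °C
Reagents that add atoms: methoxyallene, COC=C=C; 4-methoxybenzyl bromide, COc1ccc(CBr)cc1
Why: α‑Lithiation of the alkoxyallene and SN2 opening of the terminal epoxide at its CH2 (C9) form the C8–C9 bond with C10 untouched, and the lithium alkoxide is benzylated in the same flask (Williamson etherification).

Step 6
Reactants: 4 dienol; 14 allene; 15 N-iodosuccinimide
Product: 16 mixed methyl ketal in which O–C6 of 4 is bound to C8 of a (5R)-2-iodo-3-methoxy-5-[(4-methoxyphenyl)methoxy]-6-methyl-6-(triethylsilyloxy)hept-1-en-3-yl unit (both C8 epimers)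
Conditions: N-iodosuccinimide, 2,6-di-tert-butylpyridine, CH2Cl2, −78 → −40 °C, dark
Reagents that add atoms: N-iodosuccinimide, O=C1CCC(=O)N1I
Why: Haloacetalisation (first stage of a Ueno–Stork sequence): iodonium attacks the central allene carbon C7 of the electron‑rich alkoxyallene and the oxocarbenium ion at C8 is trapped by the only free hydroxyl (O–C6 of 4); the new ketal centre forms unselectively, which is of no consequence.

Step 7
Reactants: 16 iodo ketal
Product: 17 (3aR,7R,7aS)-2-methoxy-7-[(4-methoxyphenyl)methoxy]-2-{(2R)-2-[(4-methoxyphenyl)methoxy]-3-methyl-3-(triethylsilyloxy)butyl}-6-methyl-3-methylidene-2,3,3a,4,7,7a-hexahydro-1-benzofuran (cis-fused; both C8 epimers)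
Conditions: Bu3SnH (syringe pump), Et3B, air, toluene (0.01 M), 0 → 23 °C
Reagents that add atoms: none
Why: Bu3Sn• (Et3B/O2 initiation) abstracts iodine from C7, and the σ‑vinyl radical adds to C1, the terminus of the ring diene C1=C2–C3=C4, to give a C2–C3–C4 allyl radical that takes hydrogen from Bu3SnH. The closest known reaction type is the Ueno–Stork haloacetal radical cyclisation in its vinyl‑radical form, in which 2‑haloallyl acetals of allylic alcohols close to 3‑methylidene‑tetrahydrofurans. The one ring formed, the tetrahydrofuran O6–C8–C7–C1–C6, closes in the 5‑exo‑trig mode. The new stereocentre C1 is fixed by the tether, because the two‑atom C8–C7 arm hangs from O–C6 and can reach only the face of C1 syn to that oxygen, so the ring fusion is cis and C7 ends up cis to O–C6 as in the target; C8 stays an epimer mixture that is erased in step 11. The step needs 5‑exo attack at C1 instead of 6‑endo attack at C2, which the ring‑size preference and the allylic stabilisation of the 5‑exo adduct secure, and hydrogen delivery to C2 instead of C4, which the lower hindrance of the secondary terminus and the formation of the trisubstituted C3=C4 alkene secure. Direct reduction of the vinyl radical is held back by slow addition of the stannane at high dilution.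

Step 8
Reactants: 17 bicyclic ketal
Product: 18 (3aR,7R,7aS)-2-[(2R)-2-hydroxy-3-methyl-3-(triethylsilyloxy)butyl]-2-methoxy-6-methyl-3-methylidene-2,3,3a,4,7,7a-hexahydro-1-benzofuran-7-ol (free HO–C5 and HO–C10)
Conditions: DDQ (2.6 equiv), CH2Cl2/pH 7 phosphate buffer, 0 °C
Reagents that add atoms: none
Why: Oxidative cleavage of both 4‑methoxybenzyl ethers (benzylic hydride abstraction, hydrolysis of the oxocarbenium ions) in a buffered two‑phase medium that should spare the ketal, the silyl ether and the alkenes.

Step 9
Reactants: 18 diol; 19 tert-butyl hydroperoxide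
Product: 20 epoxy diol: 18 with an oxirane across C3–C4 on the face of HO–C5
Conditions: VO(acac)2 (5 mol%), t-BuOOH, CH2Cl2, 0 → 23 °C
Reagents that add atoms: tert-butyl hydroperoxide, CC(C)(C)OO
Why: Hydroxyl‑directed epoxidation: the vanadium alkylperoxide bound to the allylic HO–C5 delivers oxygen to C3=C4 on the face of that hydroxyl, setting C4–O cis to C5–O (C3–O on the same face is inverted in step 11), while the non‑allylic exocyclic alkene is left alone.

Step 10
Reactants: 20 epoxy diol; 21 angelic anhydride [(Z)-2-methylbut-2-enoic anhydride]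
Product: 23 bis-angelate of 20 at O–C5 and O–C10, via dilithium 5,10-dialkoxide 22 (not isolated)
Conditions: LiN(SiMe3)2 (2.2 equiv), THF, −78 °C; angelic anhydride (3 equiv), −78 → 0 °C
Reagents that add atoms: angelic anhydride, C/C=C(/C)C(=O)OC(=O)/C(C)=C\C
Why: Acylation of the two secondary lithium alkoxides by the symmetric anhydride at low temperature without a nucleophilic amine catalyst, conditions under which the Z‑angelate should not isomerise to tiglate; the cis‑epoxy alkoxide cannot undergo Payne migration and the tertiary oxygen is silylated.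

Step 11
Reactants: 23 bis-angelate; 24 water
Product: 25 C8 ketone: the target skeleton with C8=O and free hydroxyls at C3, C4, C6 and C11 (1R,3S,4R,5S,6S,10R)
Conditions: HClO4 (0.1 M aq.), THF, 0 → 23 °C
Reagents that add atoms: water, O
Why: Acid hydrolysis opens the methyl ketal to the C8 ketone and HO–C6, cleaves the tertiary silyl ether, and opens the protonated epoxide by trans‑diaxial (Fürst–Plattner) attack of water at C3 from the face opposite the epoxide, which inverts C3 and keeps C4–O cis to C5–O; attack at C4 is disfavoured by the inductive effect of the vicinal acyloxy group and by the triaxial chair it would need, and the cis‑placed C5 ester cannot participate.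

Step 12
Reactants: 25 enone
Product: 26 CNP0108485.1 (1R,3S,4R,5S,6S,8R,10R in the locants above)
Conditions: (S)-1-methyl-3,3-diphenyltetrahydro-1H,3H-pyrrolo[1,2-c][1,3,2]oxazaborole (0.5 equiv), catecholborane, CH2Cl2/toluene, −78 → −40 °C; MeOH
Reagents that add atoms: none
Why: Corey–Bakshi–Shibata reduction: the α‑branched alkenyl group (C7) acts as the large substituent and CH2‑9 as the small one, so the (S)‑oxazaborolidine should deliver hydride to give the (R)‑carbinol at C8 by reagent control with 1,2‑selectivity, and catecholborane tolerates the free hydroxyls.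

**Compound list**

1 | (1S,2R)-3-methylcyclohexa-3,5-diene-1,2-diol | CC1=CC=C[C@H](O)[C@@H]1O | starting material
2 | 4-methoxybenzaldehyde dimethyl acetal | COC(OC)c1ccc(OC)cc1 | starting material
3 | (3aR,7aS)-2-(4-methoxyphenyl)-4-methyl-3a,7a-dihydro-1,3-benzodioxole, acetal epimers | CC1=CC=C[C@@H]2OC(c3ccc(OC)cc3)O[C@H]12 | intermediate
4 | (1S,6R)-6-[(4-methoxyphenyl)methoxy]-5-methylcyclohexa-2,4-dien-1-ol | CC1=CC=C[C@H](O)[C@@H]1OCc1ccc(OC)cc1 | intermediate
5 | methyl (2R)-oxirane-2-carboxylate | COC(=O)[C@H]1CO1 | starting material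
6 | methylmagnesium chloride | C[Mg]Cl | starting material
7 | 2-[(2R)-oxiran-2-yl]propan-2-ol | CC(C)(O)[C@H]1CO1 | intermediate
8 | triethylsilyl trifluoromethanesulfonate | CC[Si](CC)(CC)OS(=O)(=O)C(F)(F)F | starting material
9 | triethyl{[2-((2R)-oxiran-2-yl)propan-2-yl]oxy}silane | CC[Si](CC)(CC)OC(C)(C)[C@H]1CO1 | intermediate
10 | methoxyallene (1-methoxypropa-1,2-diene) | COC=C=C | starting material
11 | 4-methoxybenzyl bromide | COc1ccc(CBr)cc1 | starting material
12 | 1-lithio-1-methoxyallene | [Li]C(OC)=C=C | intermediate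
13 | lithium (3R)-5-methoxy-2-methyl-2-(triethylsilyloxy)hepta-5,6-dien-3-olate | C=C=C(OC)C[C@@H]([O-])C(C)(C)O[Si](CC)(CC)CC.[Li+] | intermediate
14 | {[(3R)-5-methoxy-3-[(4-methoxyphenyl)methoxy]-2-methylhepta-5,6-dien-2-yl]oxy}triethylsilane | C=C=C(OC)C[C@@H](OCc1ccc(OC)cc1)C(C)(C)O[Si](CC)(CC)CC | intermediate
15 | N-iodosuccinimide | O=C1CCC(=O)N1I | starting material
16 | iodo ketal: O–C6 of 4 bound to C8 (OMe, C7(I)=CH2, chain), C8 epimers | CC1=CC=C[C@H](OC(OC)(C(I)=C)C[C@@H](OCc2ccc(OC)cc2)C(C)(C)O[Si](CC)(CC)CC)[C@@H]1OCc1ccc(OC)cc1 | intermediate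
17 | cis-fused 2-methoxy-3-methylidene-hexahydrobenzofuran ketal, bis-PMB ether, C8 epimers | C=C1[C@H]2CC=C(C)[C@@H](OCc3ccc(OC)cc3)[C@H]2OC1(OC)C[C@@H](OCc1ccc(OC)cc1)C(C)(C)O[Si](CC)(CC)CC | intermediate
18 | diol (HO–C5, HO–C10) of the bicyclic ketal | C=C1[C@H]2CC=C(C)[C@@H](O)[C@H]2OC1(OC)C[C@@H](O)C(C)(C)O[Si](CC)(CC)CC | intermediate
19 | tert-butyl hydroperoxide | CC(C)(C)OO | starting material
20 | epoxy diol (C3–C4 oxirane cis to HO–C5) | C=C1[C@H]2C[C@H]3O[C@@]3(C)[C@@H](O)[C@H]2OC1(OC)C[C@@H](O)C(C)(C)O[Si](CC)(CC)CC | intermediate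
21 | angelic anhydride | C/C=C(/C)C(=O)OC(=O)/C(C)=C\C | starting material
22 | dilithium 5,10-dialkoxide of 20 | C=C1[C@H]2C[C@H]3O[C@@]3(C)[C@@H]([O-])[C@H]2OC1(OC)C[C@@H]([O-])C(C)(C)O[Si](CC)(CC)CC.[Li+].[Li+] | intermediate
23 | 5,10-bis-angelate of the epoxy ketal | C=C1[C@H]2C[C@H]3O[C@@]3(C)[C@@H](OC(=O)/C(C)=C\C)[C@H]2OC1(OC)C[C@@H](OC(=O)/C(C)=C\C)C(C)(C)O[Si](CC)(CC)CC | intermediate
24 | water | O | starting material
25 | C8 ketone (8-oxo precursor of the target) | C=C(C(=O)C[C@@H](OC(=O)/C(C)=C\C)C(C)(C)O)[C@H]1C[C@H](O)[C@@](C)(O)[C@@H](OC(=O)/C(C)=C\C)[C@H]1O | intermediate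
26 | CNP0108485.1 | C=C([C@H](O)C[C@@H](OC(=O)/C(C)=C\C)C(C)(C)O)[C@H]1C[C@H](O)[C@@](C)(O)[C@@H](OC(=O)/C(C)=C\C)[C@H]1O | target

**Step count and risks**

Total steps: 12. Longest linear sequence: 10 steps (5 → 26); the ring branch from 1 is 9 steps.

Most likely to fail, in this order:

1. Step 7. Hydrogen may reach the vinyl radical before ring closure (direct reduction, or a 1,5‑shift from C5–H), and the allyl radical may take hydrogen at C4 and misplace the ring alkene. The fallback sets out from 16 and comes back at 17, with no new compound. The ring is closed by organopalladium chemistry (Pd(PPh3)4, HCO2Na, Bu4NCl, DMF, 60 °C): oxidative addition of the C7–I bond to zerovalent palladium, syn 5‑exo carbopalladation of C1=C2 (cis fusion again enforced by the tether), and hydride capture of the C2–C4 π‑allylpalladium (reductive Heck‑type cyclisation with anion capture); hydride delivery to the less hindered C2 would give 17.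

2. Step 11. Water may open the epoxide at the tertiary C4 instead of C3, and the acid may cause acyl migration or elimination of the β‑acyloxy ketone. The fallback sets out from 20 and comes back at 25, and opens the epoxide before any ester is present. Hydroxide (KOH, DMSO/H2O, 80 °C) attacks the secondary C3 in an unambiguous SN2, trans‑diaxial opening to give the tetrol F1. Bu4NF removes the silyl group to give the pentol F2. Bu2SnO followed by angelic anhydride acylates the secondary oxygen of each stannylene acetal (the cis C4/C5 diol and the C10/C11 diol) and leaves the axial, trans‑disposed HO–C3 free, giving the bis‑angelate F3. Pyridinium p‑toluenesulfonate in wet acetone then hydrolyses only the ketal to give 25.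

3. Step 6. The hindered secondary dienol may lose the race for the iodo‑oxocarbenium ion to proton loss or to the silyl ether oxygen on C11, and the acid‑sensitive dienol may aromatise. The fallback sets out from 4 and comes back at 16, and moves the allene onto the ring so that the final nucleophile is methanol. O–C6 of 4 is alkylated (NaH, propargyl bromide, THF, 0 °C) to the propargyl ether F4. KOt‑Bu in THF isomerises it to the allenyl ether F5. Lithiation (n‑BuLi, −78 °C), opening of epoxide 9 and trapping with 4‑methoxybenzyl bromide give the substituted allenyl ether F6. N‑iodosuccinimide in CH2Cl2/MeOH with NaHCO3 then gives 16 by iodomethoxylation.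

Further compounds
F0 | step 7 | none | none
F1 | step 11 | tetrol ketal (epoxide of 20 opened at C3 by hydroxide; silyl ether retained) | C=C1[C@H]2C[C@H](O)[C@@](C)(O)[C@@H](O)[C@H]2OC1(OC)C[C@@H](O)C(C)(C)O[Si](CC)(CC)CC
F2 | step 11 | pentol ketal (F1 without the silyl group) | C=C1[C@H]2C[C@H](O)[C@@](C)(O)[C@@H](O)[C@H]2OC1(OC)C[C@@H](O)C(C)(C)O
F3 | step 11 | 5,10-bis-angelate of F2 | C=C1[C@H]2C[C@H](O)[C@@](C)(O)[C@@H](OC(=O)/C(C)=C\C)[C@H]2OC1(OC)C[C@@H](OC(=O)/C(C)=C\C)C(C)(C)O
F4 | step 6 | propargyl ether of 4 at O–C6 | CC1=CC=C[C@H](OCC#C)[C@@H]1OCc1ccc(OC)cc1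
F5 | step 6 | allenyl ether of 4 at O–C6 | CC1=CC=C[C@H](OC=C=C)[C@@H]1OCc1ccc(OC)cc1
F6 | step 6 | allenyl ether carrying the C9–C11 chain on C8 | CC1=CC=C[C@H](OC(=C=C)C[C@@H](OCc2ccc(OC)cc2)C(C)(C)O[Si](CC)(CC)CC)[C@@H]1OCc1ccc(OC)cc1
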